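Ring B, the ring-fusion carbon C5 and C4 are all present in (R)-carvone, so everything rests on disconnecting C3–C4 of ring A. The key step exploits the gem-dimethyl quaternary C4 of ring A next to C5: hydrogen-atom transfer to the isopropenyl group completes the gem-dimethyl group and leaves a tertiary C4 radical that closes ring A 6-endo onto a vinyl sulfone, giving the trans-decalin in one operation. The precursor is carvone doubly alkylated at the future C10, with methyl cis and 2-(phenylsulfonyl)allyl trans to isopropenyl. The sulfone is retained by design: one dissolving-metal step removes it while turning the enone into the C8=C9 enol triflate that accepts C11 and the arene.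

Key step: step 3

Remark: drimane numbering is used (ring A = C1–C5 and C10; ring B = C5–C10; C11 = chloroalkene carbon; α = face of H5, β = face of the C10 methyl); the E chloroalkene (Cl syn to C8, aryl syn to C10) is assumed to be the less stable isomer and is therefore made under kinetic control; radicals and cations are transient and carry no number.

Step 1
Reactants: 1 (R)-(−)-carvone; 2 iodomethane
Product: 4 (5R,6RS)-6-methylcarvone (C6 epimers), via lithium dienolate of carvone 3 (not isolated)
Conditions: LDA (1.1 equiv), THF, −78 °C; MeI, −78 → 0 °C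
Reagents that add atoms: iodomethane, CI
Why: Kinetic α'-deprotonation of the cross-conjugated enone and C-methylation of the enolate (enolate alkylation); the C6 configuration does not matter because this centre is enolised again in step 2.

Step 2
Reactants: 4 (5R,6RS)-6-methylcarvone; 5 2-(phenylsulfonyl)allyl bromide
Product: 7 (5S,6S)-2,6-dimethyl-6-[2-(phenylsulfonyl)prop-2-en-1-yl]-5-(prop-1-en-2-yl)cyclohex-2-en-1-one (6-CH3 cis to isopropenyl; sulfonylallyl trans), via lithium enolate of 6-methylcarvone 6 (not isolated)
Conditions: LDA (1.2 equiv), THF, −78 → −40 °C; then 5, −78 → −20 °C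
Reagents that add atoms: 2-(phenylsulfonyl)allyl bromide, C=C(CBr)S(=O)(=O)c1ccccc1
Why: Enolate alkylation (addition–elimination, SN2', on the bromomethyl vinyl sulfone, which gives the same constitution as SN2); the electrophile should approach the tetrasubstituted enolate anti to the neighbouring isopropenyl group, so the new quaternary centre carries CH3 cis and the chain trans to isopropenyl.

Step 3
Reactants: 7 (5S,6S)-2,6-dimethyl-6-[2-(phenylsulfonyl)prop-2-en-1-yl]-5-(prop-1-en-2-yl)cyclohex-2-en-1-one
Product: 8 2α-(phenylsulfonyl)-11-nordrim-7-en-9-one (trans-fused; 5α-H; 10β-CH3; sulfone equatorial)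
Conditions: Fe(acac)3 (30 mol %), PhSiH3 (2.5 equiv), EtOH/(CH2OH)2 (5:1), 0.02 M, 60 °C
Reagents that add atoms: none
Why: An iron hydride formed from Fe(acac)3 and PhSiH3 should transfer a hydrogen atom to the CH2 of the electron-neutral isopropenyl group, giving the tertiary C4 radical with the gem-dimethyl group complete; this nucleophilic radical adds to the unsubstituted C3 terminus of the vinyl sulfone, and the α-sulfonyl radical is reduced and protonated by ethanol. The closest known reaction type is the iron-hydride HAT reductive olefin coupling (Giese-type addition of an unactivated alkene to an acceptor alkene), run here intramolecularly. Ring A closes in the 6-endo mode, which should beat 5-exo because the attack is polarity-matched at the β-carbon of the vinyl sulfone and the α-carbon is substituted. The only new stereocentre is the sulfone-bearing C2, expected equatorial after protonation and erased in step 4; C5 and C10 are untouched, so the trans ring fusion follows from the anti alkylation of step 2, which places C4 and C1 trans-diequatorial on ring B. The step needs HAT at the isopropenyl group in preference to the electron-poor enone and vinyl sulfone, and a C4 radical instead of a cation (no elimination towards C5); the electronics of the substrate and the neutral conditions should secure both.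

Step 4
Reactants: 8 2α-(phenylsulfonyl)-11-nordrim-7-en-9-one
Product: 10 11-nordrim-8-en-9-yl trifluoromethanesulfonate (5α-H; 10β-CH3), via C8=C9 lithium enolate 9 (not isolated)
Conditions: Li (8 equiv), NH3(l)/THF, t-BuOH (2 equiv), −78 °C; isoprene; evaporate NH3; PhNTf2 (2.5 equiv), THF, 0 °C → rt
Reagents that add atoms: N-phenylbis(trifluoromethanesulfonimide), O=S(=O)(N(c1ccccc1)S(=O)(=O)C(F)(F)F)C(F)(F)F
Why: Dissolving-metal reduction should convert the enone into the regiodefined C8=C9 lithium enolate and cleave the secondary C–SO2Ph bond (reductive desulfonylation), and the enolate is then O-triflated (enone reduction–enolate trapping); no stereocentre is formed.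

Step 5
Reactants: 11 5-bromovanillin
Product: 12 2-bromo-6-methoxybenzene-1,4-diol
Conditions: H2O2 (30 % aq.), NaOH (aq.), 0 °C → rt, N2; then HCl
Reagents that add atoms: hydrogen peroxide, OO
Why: Dakin oxidation of a para-hydroxybenzaldehyde (hydroperoxide addition, aryl migration, hydrolysis of the aryl formate) gives the hydroquinone with the substitution pattern of the target arene.

Step 6
Reactants: 12 2-bromo-6-methoxybenzene-1,4-diol; 2 iodomethane
Product: 13 1-bromo-2,3,5-trimethoxybenzene
Conditions: MeI (3 equiv), K2CO3, acetone, reflux, N2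
Reagents that add atoms: iodomethane, CI
Why: Williamson O-methylation of both phenols gives ethers that survive every later step and are removed oxidatively at the end.

Step 7
Reactants: 13 1-bromo-2,3,5-trimethoxybenzene
Product: 15 4,4,5,5-tetramethyl-2-(2,3,5-trimethoxyphenyl)-1,3,2-dioxaborolane, via (2,3,5-trimethoxyphenyl)lithium 14 (not isolated)
Conditions: n-BuLi (1.05 equiv), THF, −78 °C; i-PrOBpin (1.3 equiv), −78 °C → rt; aq. NH4Cl
Reagents that add atoms: 2-isopropoxy-4,4,5,5-tetramethyl-1,3,2-dioxaborolane, CC(C)OB1OC(C)(C)C(C)(C)O1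
Why: Bromine–lithium exchange at −78 °C is faster than ortho-deprotonation and fixes the position of the aryllithium, which is trapped by the borate ester (borylation via halogen–metal exchange).

Step 8
Reactants: 10 11-nordrim-8-en-9-yl trifluoromethanesulfonate; 15 4,4,5,5-tetramethyl-2-(2,3,5-trimethoxyphenyl)-1,3,2-dioxaborolane; 16 carbon monoxide
Product: 17 11-(2,3,5-trimethoxyphenyl)drim-8-en-11-one (5α-H; 10β-CH3)
Conditions: PdCl2(dppf) (5 mol %), K2CO3 (3 equiv), CO (1 atm), anisole/H2O (20:1), 80 °C
Reagents that add atoms: carbon monoxide, [C-]#[O+]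
Why: Carbonylative Suzuki–Miyaura coupling: after oxidative addition of the tetrasubstituted enol triflate, CO insertion should outrun direct coupling (slowed by the flanking quaternary C10 and the C8 methyl), and the acyl-palladium species couples with the aryl boronate to install C11 and the arene together.

Step 9
Reactants: 17 11-(2,3,5-trimethoxyphenyl)drim-8-en-11-one
Product: 19 11-(2,3,5-trimethoxyphenyl)drim-8(12)-en-11-one (9α-H; aroyl 9β), via potassium dienolate 18 (not isolated)
Conditions: KHMDS (1.5 equiv), THF, −78 → −20 °C; inverse quench into AcOH/THF, −78 °C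
Reagents that add atoms: none
Why: Deconjugative protonation: γ-deprotonation at the C8 methyl, which lies syn to the carbonyl, gives the dienolate, and kinetic protonation at the α-carbon C9 from the α-face (opposite the axial C10 methyl) should give the β,γ-unsaturated ketone with the aroyl group equatorial, which is also the stable C9 configuration.

Step 10
Reactants: 19 11-(2,3,5-trimethoxyphenyl)drim-8(12)-en-11-one
Product: 20 11-(2,3,5-trimethoxyphenyl)driman-11-one with the C8 methyl β (axial; 8α-H; 9α-H; 5α-H; 10β-CH3)
Conditions: H2 (1 atm), 10 % Pd/C, EtOAc, rt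
Reagents that add atoms: none
Why: Heterogeneous hydrogenation of the exocyclic 1,1-disubstituted alkene; the β-face is screened by the axial C10 methyl and the 9β-aroyl group, so hydrogen should be delivered to C8 from the α-face and the C8 methyl becomes β (axial), while the hindered aryl ketone and the aryl ethers are left alone.

Step 11
Reactants: 20 11-(2,3,5-trimethoxyphenyl)driman-11-one with the C8 methyl β
Product: 22 (Z)-11-(2,3,5-trimethoxyphenyl)drim-9(11)-en-11-yl trifluoromethanesulfonate with the C8 methyl β (TfO syn to C10), via potassium enolate 21 (not isolated)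
Conditions: KHMDS (1.5 equiv), THF, −78 → 0 °C; PhNTf2 (1.5 equiv), −78 °C → rt
Reagents that add atoms: N-phenylbis(trifluoromethanesulfonimide), O=S(=O)(N(c1ccccc1)S(=O)(=O)C(F)(F)F)C(F)(F)F
Why: Deprotonation at C9, the only enolisable position, and O-sulfonylation of the tetrasubstituted enolate (enol triflate formation); the enolate is expected to place oxygen syn to the bulkier C10, but the geometry is immaterial because step 12 is stereoconvergent.

Step 12
Reactants: 22 (Z)-11-(2,3,5-trimethoxyphenyl)drim-9(11)-en-11-yl trifluoromethanesulfonate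
Product: 23 (E)-11-chloro-11-(2,3,5-trimethoxyphenyl)drim-9(11)-ene with the C8 methyl β (Cl syn to C8; aryl syn to C10)
Conditions: n-Bu4NCl (10 equiv), 2,6-di-tert-butylpyridine (2 equiv), HFIP, 40 °C
Reagents that add atoms: tetrabutylammonium chloride, CCCC[N+](CCCC)(CCCC)CCCC.[Cl-]
Why: Vinylic SN1 substitution (solvolytic ionisation of an α-aryl enol triflate with halide capture): the ortho-methoxy aryl ring, already perpendicular to the alkene plane, stabilises a linear C11 vinyl cation whose empty orbital lies in the C8–C9–C10 plane, and chloride should enter from the open C8 side (equatorial H8, axial C8 methyl) because the C10 side is blocked by C1H2, so either triflate isomer converges on the E chloride under kinetic control, and any hydrolysis only returns 20.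

Step 13
Reactants: 23 (E)-11-chloro-11-(2,3,5-trimethoxyphenyl)drim-9(11)-ene with the C8 methyl β
Product: 24 2-{(E)-chloro[(2S,4aS,8aS)-2,5,5,8a-tetramethyloctahydronaphthalen-1(2H)-ylidene]methyl}-6-methoxycyclohexa-2,5-diene-1,4-dione
Conditions: CAN (2.5 equiv), MeCN/H2O (2:1), 0 °C
Reagents that add atoms: water, O
Why: Oxidative demethylation of the 1,4-dimethoxyarene with cerium(IV) (arene radical cation, water addition, loss of methanol) should give the para-quinone with the 3-methoxy group retained, while the twisted, chlorine-bearing alkene is a poorer electron donor than the trimethoxyarene and is left alone.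

Step 14
Reactants: 24 2-{(E)-chloro[(2S,4aS,8aS)-2,5,5,8a-tetramethyloctahydronaphthalen-1(2H)-ylidene]methyl}-6-methoxycyclohexa-2,5-diene-1,4-dione
Product: 25 2-{(E)-chloro[(2S,4aS,8aS)-2,5,5,8a-tetramethyloctahydronaphthalen-1(2H)-ylidene]methyl}-6-methoxybenzene-1,4-diol (target)
Conditions: Na2S2O4 (aq.), THF/H2O, rt, argon
Reagents that add atoms: none
Why: Two-electron reduction of the quinone by dithionite gives the hydroquinone under neutral conditions that neither isomerise nor reduce the vinyl chloride.

Compound list
1 | (R)-(−)-carvone | CC1=CC[C@H](CC1=O)C(C)=C | starting material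
2 | iodomethane | CI | starting material
3 | lithium dienolate of carvone (O–Li on C1; C1=C6) | CC1=CC[C@H](C=C1O[Li])C(C)=C | intermediate
4 | (5R,6RS)-2,6-dimethyl-5-(prop-1-en-2-yl)cyclohex-2-en-1-one (6-methylcarvone, C6 epimers) | CC1=CC[C@@H](C(C)=C)C(C)C1=O | intermediate
5 | 2-(phenylsulfonyl)allyl bromide | C=C(CBr)S(=O)(=O)c1ccccc1 | starting material
6 | lithium enolate of 6-methylcarvone (C1=C6) | CC1=CC[C@@H](C(C)=C)C(C)=C1O[Li] | intermediate
7 | (5S,6S)-2,6-dimethyl-6-[2-(phenylsulfonyl)prop-2-en-1-yl]-5-(prop-1-en-2-yl)cyclohex-2-en-1-one (6-CH3 cis, sulfonylallyl trans to isopropenyl) | O=C2C(C)=CC[C@@H](C(C)=C)[C@]2(C)CC(=C)S(=O)(=O)c1ccccc1 | intermediate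
8 | 2α-(phenylsulfonyl)-11-nordrim-7-en-9-one (trans-fused, 5α-H, 10β-CH3, equatorial sulfone) | O=C2C(C)=CC[C@H]3C(C)(C)C[C@H](S(=O)(=O)c1ccccc1)C[C@]23C | intermediate
9 | lithium 11-nordrim-8-en-9-olate (5α-H, 10β-CH3) | CC1=C(O[Li])[C@@]2(C)CCCC(C)(C)[C@@H]2CC1 | intermediate
10 | 11-nordrim-8-en-9-yl trifluoromethanesulfonate (5α-H, 10β-CH3) | CC1=C(OS(=O)(=O)C(F)(F)F)[C@@]2(C)CCCC(C)(C)[C@@H]2CC1 | intermediate
11 | 5-bromovanillin | O=Cc1cc(Br)c(O)c(OC)c1 | starting material
12 | 2-bromo-6-methoxybenzene-1,4-diol | COc1cc(O)cc(Br)c1O | intermediate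
13 | 1-bromo-2,3,5-trimethoxybenzene | COc1cc(OC)cc(Br)c1OC | intermediate
14 | (2,3,5-trimethoxyphenyl)lithium | COc1cc(OC)cc([Li])c1OC | intermediate
15 | 4,4,5,5-tetramethyl-2-(2,3,5-trimethoxyphenyl)-1,3,2-dioxaborolane | COc1cc(OC)cc(B2OC(C)(C)C(C)(C)O2)c1OC | intermediate
16 | carbon monoxide | [C-]#[O+] | starting material
17 | 11-(2,3,5-trimethoxyphenyl)drim-8-en-11-one (5α-H, 10β-CH3) | COc1cc(OC)cc(C(=O)C2=C(C)CC[C@H]3C(C)(C)CCC[C@]23C)c1OC | intermediate
18 | potassium dienolate of 17 (C9=C11 and C8=C12; C9=C11 geometry not defined) | COc1cc(OC)cc(C(O[K])=C2C(=C)CC[C@H]3C(C)(C)CCC[C@]23C)c1OC | intermediate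
19 | 11-(2,3,5-trimethoxyphenyl)drim-8(12)-en-11-one (9α-H, 9β-aroyl, 5α-H, 10β-CH3) | COc1cc(OC)cc(C(=O)[C@H]2C(=C)CC[C@H]3C(C)(C)CCC[C@]23C)c1OC | intermediate
20 | 11-(2,3,5-trimethoxyphenyl)driman-11-one with C8 methyl β (8α-H, 9α-H, 5α-H, 10β-CH3) | COc1cc(OC)cc(C(=O)[C@H]2[C@@H](C)CC[C@H]3C(C)(C)CCC[C@]23C)c1OC | intermediate
21 | potassium (Z)-enolate of 20 (O syn to C10) | COc1cc(OC)cc(/C(O[K])=C2\[C@@H](C)CC[C@H]3C(C)(C)CCC[C@]23C)c1OC | intermediate
22 | (Z)-11-(2,3,5-trimethoxyphenyl)drim-9(11)-en-11-yl trifluoromethanesulfonate, C8 methyl β (TfO syn to C10) | COc1cc(OC)cc(/C(OS(=O)(=O)C(F)(F)F)=C2\[C@@H](C)CC[C@H]3C(C)(C)CCC[C@]23C)c1OC | intermediate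
23 | (E)-11-chloro-11-(2,3,5-trimethoxyphenyl)drim-9(11)-ene, C8 methyl β (Cl syn to C8, aryl syn to C10) | COc1cc(OC)cc(/C(Cl)=C2/[C@@H](C)CC[C@H]3C(C)(C)CCC[C@]23C)c1OC | intermediate
24 | 2-{(E)-chloro[(2S,4aS,8aS)-2,5,5,8a-tetramethyloctahydronaphthalen-1(2H)-ylidene]methyl}-6-methoxycyclohexa-2,5-diene-1,4-dione | COC1=CC(=O)C=C(/C(Cl)=C2/[C@@H](C)CC[C@H]3C(C)(C)CCC[C@]23C)C1=O | intermediate
25 | 2-{(E)-chloro[(2S,4aS,8aS)-2,5,5,8a-tetramethyloctahydronaphthalen-1(2H)-ylidene]methyl}-6-methoxybenzene-1,4-diol | COc1cc(O)cc(/C(Cl)=C2/[C@@H](C)CC[C@H]3C(C)(C)CCC[C@]23C)c1O | target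

Total step count: 14. Longest linear sequence: 11 steps (steps 1–4 and 8–14, from (R)-carvone).

Steps most likely to fail

Step 12. The triflate may ionise too slowly, or chloride may capture the linear C11 cation without enough facial preference, so that the more stable Z chloride builds up. The fallback sets out from 20 and comes back at 23, and it is stereospecific by mechanism and so independent of cation capture. Reduction of 20 with LiAlH4 gives the benzylic carbinol F1. E1 dehydration through the benzylic cation (MsCl, Et3N, then warming) should give the thermodynamically preferred E-styrene F2, with the aryl group syn to C8 and H11 syn to C10. Anti addition of chlorine (Et4NCl3, one equivalent, CH2Cl2, −78 °C) should give the 9α,11-dichloride F3: the chloronium ion forms on the open α-face, and H8 lies in the alkene plane, so allylic chlorination has no pathway. The low temperature and single equivalent are meant to spare the electron-rich arene, which is the weak point of this fallback. Anti E2 loss of H11 and Cl9 with DBU or t-BuOK then inverts the alkene geometry (the classical alkene → dihalide → vinyl halide sequence) and gives 23.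

Step 9. γ-Deprotonation of the twisted, hindered aryl enone may be slow or unselective, or the amide base may attack the ketone. The fallback sets out from 10 and comes back at 19; it carries C11 as an ester, for which deconjugative protonation is routine, and brings the arene in as a nucleophile. Pd-catalysed methoxycarbonylation of 10 (Pd(OAc)2, dppf, CO, MeOH, Et3N, DMF) gives methyl drim-8-en-11-oate F4. LDA/DMPU followed by kinetic protonation gives the exocyclic β,γ-unsaturated ester methyl drim-8(12)-en-11-oate F5. DIBAL-H at −78 °C gives drim-8(12)-en-11-al F6, addition of aryllithium 14 gives the carbinol F7, and Dess–Martin oxidation gives 19.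

Step 3. Hydrogen-atom transfer may not discriminate cleanly between the isopropenyl group and the vinyl sulfone, or the C4 radical may be reduced before it cyclises. The fallback sets out from 7 and comes back at 8; it makes the same C4 radical from a halide. Markovnikov addition of HBr (HBr in AcOH, 0 °C, the reaction known for carvone itself) to the isopropenyl group gives the tertiary bromide F8. Bu3SnH/AIBN (slow addition, benzene, 80 °C) then generates the C4 radical, which closes ring A 6-endo onto the vinyl sulfone and is reduced by the stannane to 8.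

Further compounds
F1 | step 12 | 11-(2,3,5-trimethoxyphenyl)driman-11-ol with C8 methyl β (9α-H; C11 epimers) | COc1cc(OC)cc(C(O)[C@H]2[C@@H](C)CC[C@H]3C(C)(C)CCC[C@]23C)c1OC
F2 | step 12 | (E)-11-(2,3,5-trimethoxyphenyl)drim-9(11)-ene with C8 methyl β (aryl syn to C8) | COc1cc(OC)cc(/C=C2\[C@@H](C)CC[C@H]3C(C)(C)CCC[C@]23C)c1OC
F3 | step 12 | 9α,11-dichloro-11-(2,3,5-trimethoxyphenyl)drimane with C8 methyl β (anti adduct of F2) | COc1cc(OC)cc([C@H](Cl)[C@@]2(Cl)[C@@H](C)CC[C@H]3C(C)(C)CCC[C@]23C)c1OC
F4 | step 9 | methyl drim-8-en-11-oate | COC(=O)C1=C(C)CC[C@H]2C(C)(C)CCC[C@]12C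
F5 | step 9 | methyl drim-8(12)-en-11-oate (9α-H) | COC(=O)[C@H]1C(=C)CC[C@H]2C(C)(C)CCC[C@]12C
F6 | step 9 | drim-8(12)-en-11-al (9α-H) | O=C[C@H]1C(=C)CC[C@H]2C(C)(C)CCC[C@]12C
F7 | step 9 | 11-(2,3,5-trimethoxyphenyl)drim-8(12)-en-11-ol (9α-H; C11 epimers) | COc1cc(OC)cc(C(O)[C@H]2C(=C)CC[C@H]3C(C)(C)CCC[C@]23C)c1OC
F8 | step 3 | (5R,6S)-5-(2-bromopropan-2-yl)-2,6-dimethyl-6-[2-(phenylsulfonyl)prop-2-en-1-yl]cyclohex-2-en-1-one | O=C2C(C)=CC[C@@H](C(C)(C)Br)[C@]2(C)CC(=C)S(=O)(=O)c1ccccc1
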